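**Plan**

1. Numbering: ring carbons C1 (the methine) to C14 in the order C1–C2–C3=C4(CH3)–C5–C6–C7=C8(CH2OH)–C9–C10–C11=C12(CH3)–C13–C14; C15 is the carbinol carbon on C1. The target is (1R,15R).
2. Retrosynthesis: the C8 hydroxymethyl group is taken back to a methyl ester. The ring bond C1–C2 and the C15–O bond are then cut together, which opens the only ring to an achiral linear pentaene allylic alcohol. That chain is cut at C7=C8 (olefination) and C8–C9 (alkylation) into a C2–C7 aldehyde from neryl acetate, a phosphonoacetate (C8) and homofarnesyl iodide from farnesol.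
3. Forward: C8–C9 is made first, C7=C8 joins the two halves, the acetate is removed, the 14-membered ring is closed through C1–C2, and the ester is reduced last.
4. Enabling feature: C2 is allylic to the Z C3=C4 alkene and C1 carries the exocyclic tertiary carbinol C15. The C1–C2 bond of the 14-membered ring and the C15 hydroxyl are therefore the two bonds that trans addition of a C2 allyl cation and of water across an E C1=C15 alkene leaves behind.
5. Stereochemistry: Z C3=C4 comes from neryl acetate, E C11=C12 and E C1=C15 from farnesol, E C7=C8 from the olefination. C1 and C15 are created together in the ring closure, their relative configuration by anti addition to the E alkene and their absolute configuration by the chiral counter-anion.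

Key step: step 10

Remark: the sense of induction of the confined acid in step 10 cannot be deduced beforehand; the enantiomer used is the one that delivers (1R,15R)-15.

**Route**

Step 1
Reactants: 1 neryl acetate
Product: 2 (2Z)-5-(3,3-dimethyloxiran-2-yl)-3-methylpent-2-en-1-yl acetate (racemic)
Conditions: m-CPBA (1.05 equiv), CH2Cl2, −10 → 0 °C
Reagents that add atoms: m-chloroperoxybenzoic acid, `OOC(=O)c1cccc(Cl)c1` (epoxide oxygen)
Why: Prilezhaev epoxidation should take the electron-rich 6,7-alkene because the 2,3-alkene is deactivated by the allylic acetate; the new stereocentre forms as a racemate and is destroyed in step 2.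

Step 2
Reactants: 2 epoxide
Product: 4 (2Z)-3-methyl-6-oxohex-2-en-1-yl acetate, via vicinal diol 3 (not isolated)
Conditions: H5IO6, THF/H2O, 0 °C → rt
Reagents that add atoms: water, `O` (becomes the tertiary hydroxyl of 3 and leaves with the acetone)
Why: Acid-mediated epoxide hydrolysis followed in the same flask by Malaprade glycol cleavage should give the aldehyde and acetone while the Z allylic acetate is untouched.

Step 3
Reactants: 5 (2E,6E)-farnesol
Product: 6 (2E,6E)-farnesal
Conditions: 2,2,6,6-tetramethylpiperidin-1-oxyl (10 mol %), PhI(OAc)2, CH2Cl2, rt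
Reagents that add atoms: none
Why: Oxoammonium-mediated oxidation of a primary allylic alcohol should stop at the enal without isomerising the 2E alkene.

Step 4
Reactants: 6 farnesal
Product: 7 (3E,7E)-4,8,12-trimethyltrideca-1,3,7,11-tetraene
Conditions: Ph3PCH3Br, n-BuLi, THF, −78 → 0 °C
Reagents that add atoms: methyltriphenylphosphonium bromide, `C[P+](c1ccccc1)(c1ccccc1)c1ccccc1.[Br-]` (the CH2 group)
Why: Wittig methylenation of the enal with the non-stabilised ylide should give the terminal diene and leave the trisubstituted alkenes alone.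

Step 5
Reactants: 7 tetraene
Product: 9 homofarnesol [(3E,7E)-4,8,12-trimethyltrideca-3,7,11-trien-1-ol], via alkylborane 8 (not isolated)
Conditions: 9-borabicyclo[3.3.1]nonane, THF, 0 °C → rt; then NaOH, H2O2, 0 °C
Reagents that add atoms: 9-borabicyclo[3.3.1]nonane, `B1C2CCCC1CCC2` (boron of 8 only); hydrogen peroxide, `OO` (hydroxyl oxygen of 9)
Why: Anti-Markovnikov hydroboration with the bulky dialkylborane should be selective for the monosubstituted terminal alkene of the diene, and oxidation then gives the primary alcohol (hydroboration–oxidation).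

Step 6
Reactants: 9 homofarnesol
Product: 10 homofarnesyl iodide [(3E,7E)-1-iodo-4,8,12-trimethyltrideca-3,7,11-triene]
Conditions: PPh3, I2, imidazole, CH2Cl2, 0 °C
Reagents that add atoms: iodine, `II`
Why: Appel-type iodination should convert the primary homoallylic alcohol into the iodide by SN2 displacement without touching the alkenes.

Step 7
Reactants: 10 homofarnesyl iodide; 11 methyl 2-(diethoxyphosphoryl)acetate
Product: 12 methyl (5E,9E)-2-(diethoxyphosphoryl)-6,10,14-trimethylpentadeca-5,9,13-trienoate (racemic)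
Conditions: 11 (2 equiv), NaH, DMF, 0 → 50 °C
Reagents that add atoms: none
Why: SN2 alkylation of the sodium phosphonoacetate by the primary iodide in a dipolar aprotic solvent should form C8–C9, excess 11 limiting double alkylation; the racemic stereocentre at C8 disappears in step 8.

Step 8
Reactants: 12 phosphonate; 4 aldehyde
Product: 13 methyl (2E,6Z)-8-acetoxy-6-methyl-2-[(3E,7E)-4,8,12-trimethyltrideca-3,7,11-trien-1-yl]octa-2,6-dienoate
Conditions: NaH, THF, 0 °C; then 4, 0 °C → rt
Reagents that add atoms: none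
Why: Horner–Wadsworth–Emmons olefination with a diethyl phosphonate and a sodium counter-ion should add reversibly and favour the E enoate (C6 trans to the ester), any Z isomer being removed by chromatography.

Step 9
Reactants: 13 acetate
Product: 14 methyl (2E,6Z)-8-hydroxy-6-methyl-2-[(3E,7E)-4,8,12-trimethyltrideca-3,7,11-trien-1-yl]octa-2,6-dienoate
Conditions: K2CO3, MeOH, 0 °C
Reagents that add atoms: none
Why: Base-catalysed transesterification (Zemplén type) should remove the acetate, while the methyl ester only exchanges methoxide with the solvent.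

Step 10
Reactants: 14 linear Z-allylic alcohol
Product: 15 methyl (1E,5Z,8R,11E)-8-[(2R)-2-hydroxy-6-methylhept-5-en-2-yl]-5,11-dimethylcyclotetradeca-1,5,11-triene-1-carboxylate
Conditions: imidodiphosphorimidate acid HN[P(=NSO2CF3)(O2Ar*)]2, Ar*(OH)2 = 3,3′-bis[3,5-bis(trifluoromethyl)phenyl]-1,1′-bi-2-naphthol (10 mol %; enantiomer of the acid chosen for (1R,15R)-15), CHCl3, 0.002 M, −40 → −10 °C, no drying agent; Et3N quench
Reagents that add atoms: none
Why: Proposed new method: the acid protonates the C2 hydroxyl and water leaves, giving a cisoid C2–C3–C4 allyl cation in a contact ion pair with the chiral anion; C1 of the E C1=C15 alkene attacks C2, and the water just released, still held by the anion, adds to the resulting C15 cation. The closest known reaction types are the SnCl4-promoted 14-membered cation–olefin closure of a polyprenoic acid chloride and enantioselective polyene cyclisations under confined imidodiphosphorimidate acids; a dehydrative allyl cation–olefin macrocyclisation with return of water has not been described. The 14-membered ring closes in the exo mode with respect to the attacking alkene (C1 inside the ring, C15 outside as the tertiary cation). C1 and C15 arise together: their relative configuration follows from anti addition of C2 and OH across the E alkene, their absolute configuration (1R,15R) from the alkene face that the chiral anion leaves open. The step needs C1=C15 to be the only alkene that attacks C2: C7=C8 is switched off by the conjugated ester, C11=C12 could only close a strained 10- or 11-membered ring, and the terminal alkene only an 18-membered one. High dilution, low temperature and a non-fluorinated solvent are chosen so that ether formation between two molecules, rotation of the allyl cation and protonation of the trisubstituted alkenes stay slower than ring closure.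

Step 11
Reactants: 15 macrocyclic ester
Product: 16 (2R)-2-[(1R,3Z,7E,11E)-8-(hydroxymethyl)-4,12-dimethylcyclotetradeca-3,7,11-trien-1-yl]-6-methylhept-5-en-2-ol
Conditions: i-Bu2AlH (3.5 equiv), CH2Cl2, −78 → −20 °C; aqueous potassium sodium tartrate
Reagents that add atoms: none
Why: Hydride reduction of the conjugated methyl ester by i-Bu2AlH should proceed by 1,2-addition to the allylic alcohol, the tertiary alcohol being only deprotonated and no stereocentre touched.

**Compound list**

1 | neryl acetate, (2Z)-3,7-dimethylocta-2,6-dien-1-yl acetate | `CC(C)=CCC/C(C)=C\COC(C)=O` | starting material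
2 | (2Z)-5-(3,3-dimethyloxiran-2-yl)-3-methylpent-2-en-1-yl acetate (racemic) | `CC1(C)OC1CC/C(C)=C\COC(C)=O` | intermediate
3 | (2Z)-6,7-dihydroxy-3,7-dimethyloct-2-en-1-yl acetate (racemic) | `CC(C)(O)C(O)CC/C(C)=C\COC(C)=O` | intermediate (not isolated)
4 | (2Z)-3-methyl-6-oxohex-2-en-1-yl acetate | `O=CCC/C(C)=C\COC(C)=O` | intermediate
5 | (2E,6E)-farnesol | `CC(C)=CCC/C(C)=C/CC/C(C)=C/CO` | starting material
6 | (2E,6E)-farnesal | `CC(C)=CCC/C(C)=C/CC/C(C)=C/C=O` | intermediate
7 | (3E,7E)-4,8,12-trimethyltrideca-1,3,7,11-tetraene | `CC(C)=CCC/C(C)=C/CC/C(C)=C/C=C` | intermediate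
8 | 9-[(3E,7E)-4,8,12-trimethyltrideca-3,7,11-trien-1-yl]-9-borabicyclo[3.3.1]nonane | `CC(C)=CCC/C(C)=C/CC/C(C)=C/CCB1C2CCCC1CCC2` | intermediate (not isolated)
9 | homofarnesol, (3E,7E)-4,8,12-trimethyltrideca-3,7,11-trien-1-ol | `CC(C)=CCC/C(C)=C/CC/C(C)=C/CCO` | intermediate
10 | homofarnesyl iodide, (3E,7E)-1-iodo-4,8,12-trimethyltrideca-3,7,11-triene | `CC(C)=CCC/C(C)=C/CC/C(C)=C/CCI` | intermediate
11 | methyl 2-(diethoxyphosphoryl)acetate | `CCOP(=O)(CC(=O)OC)OCC` | starting material
12 | methyl (5E,9E)-2-(diethoxyphosphoryl)-6,10,14-trimethylpentadeca-5,9,13-trienoate (racemic) | `COC(=O)C(CC/C=C(\C)CC/C=C(\C)CCC=C(C)C)P(=O)(OCC)OCC` | intermediate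
13 | methyl (2E,6Z)-8-acetoxy-6-methyl-2-[(3E,7E)-4,8,12-trimethyltrideca-3,7,11-trien-1-yl]octa-2,6-dienoate | `CC(=O)OC/C=C(/C)CC/C=C(/C(=O)OC)CC/C=C(\C)CC/C=C(\C)CCC=C(C)C` | intermediate
14 | methyl (2E,6Z)-8-hydroxy-6-methyl-2-[(3E,7E)-4,8,12-trimethyltrideca-3,7,11-trien-1-yl]octa-2,6-dienoate | `OC/C=C(/C)CC/C=C(/C(=O)OC)CC/C=C(\C)CC/C=C(\C)CCC=C(C)C` | intermediate (precursor of the key step)
15 | methyl (1E,5Z,8R,11E)-8-[(2R)-2-hydroxy-6-methylhept-5-en-2-yl]-5,11-dimethylcyclotetradeca-1,5,11-triene-1-carboxylate | `CC(C)=CCC[C@@](C)(O)[C@H]1C/C=C(/C)CC/C=C(/C(=O)OC)CC/C=C(\C)CC1` | intermediate (product of the key step)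
16 | (2R)-2-[(1R,3Z,7E,11E)-8-(hydroxymethyl)-4,12-dimethylcyclotetradeca-3,7,11-trien-1-yl]-6-methylhept-5-en-2-ol | `CC(C)=CCC[C@@](C)(O)[C@H]1C/C=C(/C)CC/C=C(/CO)CC/C=C(\C)CC1` | target

**Count**

Total steps: 11. Longest linear sequence: 9 steps (5 to 16, steps 3–11).

**Steps most likely to fail**

**Step 10 (ring closure).** Several processes may defeat it:
- Protonation of the trisubstituted alkenes may outrun ionisation and start six-membered ring formation from the chain end.
- The allyl cation may lose a proton or take the water back at C4 before C1 reaches C2.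
- The alkene face may be poorly discriminated in the ion pair.
- The tertiary alcohol formed may ionise again and eliminate.

Fallback (known chemistry): the same C1–C2 bond is closed with reversed polarity. An allyl phenyl sulfide carbanion at C2 opens a C1–C15 epoxide of fixed configuration at C1 with inversion while the C15–O bond is kept, which gives the same anti relationship. The fallback sets out from aldehyde 4 and phosphonate 11, with geraniol and methyl acetoacetate as added purchased materials, and comes back at target 16.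

Geraniol is epoxidised by Sharpless asymmetric epoxidation (Ti(OiPr)4, D-(−)-diethyl tartrate, t-BuOOH, 4 Å sieves, CH2Cl2, −20 °C) to (2R,3R)-2,3-epoxygeraniol F1. PPh3, I2 and imidazole convert it into (2S,3R)-2,3-epoxygeranyl iodide F2. γ-Alkylation of the dianion of methyl acetoacetate (NaH, then n-BuLi, THF, 0 °C) with F2 should give β-keto ester F3. Its Z enol phosphate F4 (NaH, ClP(O)(OEt)2, Et2O, 0 °C) should react with Me2CuLi (Et2O, −78 °C) with retention to give methyl (2E,6R,7R)-6,7-epoxyfarnesoate F5, which i-Bu2AlH reduces to (2E,6R,7R)-6,7-epoxyfarnesol F6.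

The conditions of steps 3 to 8 then lead in turn to the following compounds:
- epoxy enal F7 (oxoammonium oxidation);
- epoxy tetraene F8 (Wittig methylenation);
- epoxy alkylborane F9 (9-borabicyclo[3.3.1]nonane), oxidised without isolation to epoxy homofarnesol F10;
- epoxy homofarnesyl iodide F11 (PPh3, I2, imidazole);
- epoxy phosphonate F12 (11, NaH, DMF);
- epoxy enoate acetate F13 (4, NaH, THF).

K2CO3 in MeOH frees the epoxy enoate alcohol F14. PhSSPh and Bu3P in THF convert it into allyl phenyl sulfide ester F15, and i-Bu2AlH (CH2Cl2, −78 °C) reduces the ester to the hydroxymethyl sulfide F16. At high dilution, n-BuLi (2.2 equiv) with 1,4-diazabicyclo[2.2.2]octane in THF at −78 °C deprotonates the hydroxyl and C2. The carbanion should attack the epoxide at its less substituted carbon C1 and close the 14-membered ring to the macrocyclic sulfide F17. Li in EtNH2 (−78 °C) then removes the phenylsulfanyl group to give 16.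

**Step 8 (olefination).** Elimination from the α-branched phosphonate adduct may run under partly kinetic control, so that E/Z selectivity erodes and the isomers co-elute.

Fallback: the alkene geometry is fixed by a stereoretentive cross-coupling. It sets out from aldehyde 4 and alkylborane 8 (made from 7 as in step 5) and comes back at 14. Aldehyde 4 is converted by an iodo-ylide Wittig reaction (Ph3P=CHCO2Me, N-iodosuccinimide, CH2Cl2, −20 °C; then 4, K2CO3, rt) into methyl (2Z,6Z)-8-acetoxy-2-iodo-6-methylocta-2,6-dienoate F18. The acetate is removed (K2CO3, MeOH, 0 °C) to give methyl (2Z,6Z)-8-hydroxy-2-iodo-6-methylocta-2,6-dienoate F19, so that no allylic ester meets zerovalent palladium. B-alkyl Suzuki–Miyaura coupling of F19 with 8 ([1,1′-bis(diphenylphosphino)ferrocene]PdCl2, AsPh3, Cs2CO3, DMF/THF/H2O, rt) should replace iodine by C9 with retention and give 14 directly.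

**Step 7 (alkylation).** Substitution by the hindered stabilised anion at the homoallylic carbon may be slow, so that E2 elimination to the conjugated diene and double alkylation take over.

Fallback: C8–C9 is made from the borane and phosphorus is introduced afterwards. It sets out from alkylborane 8 and comes back at 12. Organoborane alkylation of methyl bromoacetate (8, potassium 2,6-di-tert-butylphenoxide, THF, 0 °C) should give methyl (5E,9E)-6,10,14-trimethylpentadeca-5,9,13-trienoate F20. Its lithium enolate (LDA, THF, −78 °C) is C-phosphinylated with ClP(OEt)2 to the phosphonite ester F21 (not isolated), which air or H2O2 oxidises to phosphonate 12.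

Further compounds
F1 | step 10 | (2R,3R)-2,3-epoxygeraniol, [(2R,3R)-3-methyl-3-(4-methylpent-3-en-1-yl)oxiran-2-yl]methanol | `OC[C@H]1O[C@]1(C)CCC=C(C)C`
F2 | step 10 | (2S,3R)-2,3-epoxygeranyl iodide (iodide of F1, epoxide unchanged) | `IC[C@H]1O[C@]1(C)CCC=C(C)C`
F3 | step 10 | methyl 5-[(2R,3R)-3-methyl-3-(4-methylpent-3-en-1-yl)oxiran-2-yl]-3-oxopentanoate | `COC(=O)CC(=O)CC[C@H]1O[C@]1(C)CCC=C(C)C`
F4 | step 10 | methyl (2Z)-3-[(diethoxyphosphoryl)oxy]-5-[(2R,3R)-3-methyl-3-(4-methylpent-3-en-1-yl)oxiran-2-yl]pent-2-enoate | `COC(=O)/C=C(\OP(=O)(OCC)OCC)CC[C@H]1O[C@]1(C)CCC=C(C)C`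
F5 | step 10 | methyl (2E,6R,7R)-6,7-epoxyfarnesoate | `COC(=O)/C=C(\C)CC[C@H]1O[C@]1(C)CCC=C(C)C`
F6 | step 10 | (2E,6R,7R)-6,7-epoxyfarnesol | `OC/C=C(\C)CC[C@H]1O[C@]1(C)CCC=C(C)C`
F7 | step 10 | (2E,6R,7R)-6,7-epoxyfarnesal | `O=C/C=C(\C)CC[C@H]1O[C@]1(C)CCC=C(C)C`
F8 | step 10 | (2R,3R)-2-methyl-3-[(3E)-3-methylhexa-3,5-dien-1-yl]-2-(4-methylpent-3-en-1-yl)oxirane | `C=C/C=C(\C)CC[C@H]1O[C@]1(C)CCC=C(C)C`
F9 | step 10 | 9-{(3E)-4-methyl-6-[(2R,3R)-3-methyl-3-(4-methylpent-3-en-1-yl)oxiran-2-yl]hex-3-en-1-yl}-9-borabicyclo[3.3.1]nonane | `C(C/C=C(\C)CC[C@H]1O[C@]1(C)CCC=C(C)C)B2C3CCCC2CCC3`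
F10 | step 10 | (3E)-4-methyl-6-[(2R,3R)-3-methyl-3-(4-methylpent-3-en-1-yl)oxiran-2-yl]hex-3-en-1-ol | `OCC/C=C(\C)CC[C@H]1O[C@]1(C)CCC=C(C)C`
F11 | step 10 | (2R,3R)-3-[(3E)-6-iodo-3-methylhex-3-en-1-yl]-2-methyl-2-(4-methylpent-3-en-1-yl)oxirane | `ICC/C=C(\C)CC[C@H]1O[C@]1(C)CCC=C(C)C`
F12 | step 10 | methyl (5E)-2-(diethoxyphosphoryl)-6-methyl-8-[(2R,3R)-3-methyl-3-(4-methylpent-3-en-1-yl)oxiran-2-yl]oct-5-enoate (racemic at C2) | `COC(=O)C(CC/C=C(\C)CC[C@H]1O[C@]1(C)CCC=C(C)C)P(=O)(OCC)OCC`
F13 | step 10 | methyl (2E,6Z)-8-acetoxy-6-methyl-2-{(3E)-4-methyl-6-[(2R,3R)-3-methyl-3-(4-methylpent-3-en-1-yl)oxiran-2-yl]hex-3-en-1-yl}octa-2,6-dienoate | `CC(=O)OC/C=C(/C)CC/C=C(/C(=O)OC)CC/C=C(\C)CC[C@H]1O[C@]1(C)CCC=C(C)C`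
F14 | step 10 | methyl (2E,6Z)-8-hydroxy-6-methyl-2-{(3E)-4-methyl-6-[(2R,3R)-3-methyl-3-(4-methylpent-3-en-1-yl)oxiran-2-yl]hex-3-en-1-yl}octa-2,6-dienoate | `OC/C=C(/C)CC/C=C(/C(=O)OC)CC/C=C(\C)CC[C@H]1O[C@]1(C)CCC=C(C)C`
F15 | step 10 | methyl (2E,6Z)-6-methyl-2-{(3E)-4-methyl-6-[(2R,3R)-3-methyl-3-(4-methylpent-3-en-1-yl)oxiran-2-yl]hex-3-en-1-yl}-8-(phenylsulfanyl)octa-2,6-dienoate | `c1ccccc1SC/C=C(/C)CC/C=C(/C(=O)OC)CC/C=C(\C)CC[C@H]1O[C@]1(C)CCC=C(C)C`
F16 | step 10 | (2E,6Z)-6-methyl-2-{(3E)-4-methyl-6-[(2R,3R)-3-methyl-3-(4-methylpent-3-en-1-yl)oxiran-2-yl]hex-3-en-1-yl}-8-(phenylsulfanyl)octa-2,6-dien-1-ol | `c1ccccc1SC/C=C(/C)CC/C=C(/CO)CC/C=C(\C)CC[C@H]1O[C@]1(C)CCC=C(C)C`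
F17 | step 10 | 2-(phenylsulfanyl) derivative of 16 (SPh on ring C2, both epimers; C1 and C15 arranged in space as in 16) | `CC(C)=CCC[C@@](C)(O)[C@H]1C(Sc2ccccc2)/C=C(/C)CC/C=C(/CO)CC/C=C(\C)CC1`
F18 | step 8 | methyl (2Z,6Z)-8-acetoxy-2-iodo-6-methylocta-2,6-dienoate | `COC(=O)/C(I)=C/CC/C(C)=C\COC(C)=O`
F19 | step 8 | methyl (2Z,6Z)-8-hydroxy-2-iodo-6-methylocta-2,6-dienoate | `COC(=O)/C(I)=C/CC/C(C)=C\CO`
F20 | step 7 | methyl (5E,9E)-6,10,14-trimethylpentadeca-5,9,13-trienoate | `COC(=O)CCC/C=C(\C)CC/C=C(\C)CCC=C(C)C`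
F21 | step 7 | methyl (5E,9E)-2-(diethoxyphosphanyl)-6,10,14-trimethylpentadeca-5,9,13-trienoate (racemic) | `COC(=O)C(CC/C=C(\C)CC/C=C(\C)CCC=C(C)C)P(OCC)OCC`
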